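**Plan**

1. Retrosynthetic cuts, in order: the C-8 ester; the ring bond C-1–C-2; the C-10 methyl/C-1 iodide and the C-8–C-9 bond (back to a C-8 aldehyde); then a bond that is not in the target, C-8–C-15, is added, which turns the seco chain into a cyclohexene; last, the lactone bonds O–C-6 and C-7–C-11 are cut together, leaving a cyclohexadiene cis-diol acetonide and methylmalonic acid.
2. Enabling feature: C-4, C-5, C-6, C-7, C-8 and C-15 map onto the benzene ring of (2-bromoethyl)benzene (side chain = C-3/C-2). Its enzymatic cis-dihydrodiol is the diene C-4=C-5–C-6=C-7 with an unsubstituted terminus C-7 next to oxygenated C-8, so an electrophilic radical enters at C-7 and the C-4–C-6 allyl cation is closed at C-6.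
3. Forward order: arene → cyclohexadiene diol (step 1) → cis-fused γ-lactone on the six-membered ring (step 3) → six-membered ring opened by glycol cleavage (step 5) → C-9/C-10/C-1/C-14 added at C-8 (steps 8, 9) → ten-membered ring closed at C-1–C-2 (step 11) → side-chain ester.
4. Stereochemistry: absolute configuration from the dioxygenase; C-6 and C-7 from annulation anti to the acetonide with cis closure; C-11 by equilibration; C-8 from a chiral phosphoric acid; 4,5-alkene geometry from the six-membered ring; 1(10)-alkene from syn-carboalumination.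
5. Helpers put in and taken out: the second carboxyl of methylmalonic acid (out in step 4), the acetonide and the C-8–C-15 bond (out in step 5), two silyl ethers (out in step 15).

Key step: step 3

Remark: germacrane numbering is used throughout (lactone O on C-6, lactone α-carbon C-11 on C-7, ester on C-8, CH2OH = C-15, C-12 = lactone C=O). The target is taken as drawn: (6R,7S,8S,11R), cis-fused lactone, H-6/H-7/H-8 mutually cis, both ring double bonds trans within the ring (1(10)E, 4Z by CIP). The dioxygenase is assumed to give the usual (1S,2R) diol with this substrate, and the 11-methyl orientation of the target (cis to H-7) is assumed to be the thermodynamically preferred one.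

**Step 1**
Reactants: 1 (2-bromoethyl)benzene
Product: 2 (1S,2R)-3-(2-bromoethyl)cyclohexa-3,5-diene-1,2-diol
Conditions: recombinant E. coli expressing toluene dioxygenase (e.g. JM109(pDTG601A)), IPTG, glucose feed, air, pH 7 buffer, 35 °C; EtOAc extraction
Reagents that add atoms: dioxygen (O=O)
Why: Enzymatic arene cis-dihydroxylation of a monosubstituted benzene puts both oxygens of O2 on the 2,3-positions from one face, so the flat ring should become the enantiopure diene diol in which C-8 and C-15 carry the cis oxygens and C-4=C-5–C-6=C-7 is the diene.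

**Step 2**
Reactants: 2 (1S,2R)-3-(2-bromoethyl)cyclohexa-3,5-diene-1,2-diol
Product: 3 (3aR,7aS)-4-(2-bromoethyl)-2,2-dimethyl-3a,7a-dihydro-1,3-benzodioxole
Conditions: 2,2-dimethoxypropane, p-TsOH (cat.), acetone, 0 °C
Reagents that add atoms: 2,2-dimethoxypropane (COC(C)(C)OC)
Why: Acid-catalysed acetonide formation on the cis-diol at 0 °C should outpace dehydration to the phenol, and the dioxolane then shields one face of the diene.

**Step 3**
Reactants: 3 (3aR,7aS)-4-(2-bromoethyl)-2,2-dimethyl-3a,7a-dihydro-1,3-benzodioxole; 4 methylmalonic acid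
Product: 5 bicyclic lactone acid (cis-fused γ-lactone on C-6/C-7 anti to the acetonide; C-11 bears CH3 and CO2H; either C-11 configuration)
Conditions: Mn(OAc)3·2H2O (2.3 equiv), 4 (3 equiv), KOAc, degassed AcOH, 50 °C
Reagents that add atoms: none
Why: The Mn(III) enolate of 4 gives, by inner-sphere electron transfer, an electrophilic tertiary α-carboxyalkyl radical that adds to the unsubstituted diene terminus C-7, and a second Mn(III) oxidises the resulting C-4/C-5/C-6 allyl radical to the allyl cation, which the pendant carboxyl captures at C-6 (radical–polar crossover), so C-7–C-11 and O–C-6 form in one operation. The closest known reaction type is the Mn(OAc)3-mediated oxidative γ-lactone annulation of alkenes and 1,3-dienes with acetic, cyanoacetic and malonic acids. The lactone closes by 5-exo attack of the carboxyl oxygen on the allyl-cation terminus C-6, which on a cyclohexenyl cation is only possible cis to the C-7 side chain. C-7 is set by radical attack anti to the dioxolane oxygen on C-8, C-6 follows from the cis closure, and C-11 is formed as a quaternary centre whose configuration does not matter because it is reset in step 4. The step needs regioselectivity for C-7 over C-4 (less hindered terminus, more substituted allyl radical), chemoselectivity for the conjugated diene over the product alkene (limiting oxidant), and capture of the cation at C-6 rather than C-4 (γ-lactone versus a strained bridged ring). The second carboxyl group is the activating group that lets the radical form at 50 °C and is removed in step 4.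

**Step 4**
Reactants: 5 bicyclic lactone acid
Product: 7 acetonide lactone with 11R methyl (methyl cis to H-7 and trans to C-8), via 11-epi lactone 6 (not isolated)
Conditions: toluene, 110 °C; then DBU (0.1 equiv), 23 °C
Reagents that add atoms: none
Why: Thermal decarboxylation of the malonic-acid-type lactone acid through its enol should give both C-11 epimers, and catalytic DBU then equilibrates them through the lactone enolate towards the isomer with the methyl group on the convex face, trans to C-8.

**Step 5**
Reactants: 7 acetonide lactone
Product: 9 dialdehyde lactone (CHO = C-8 on C-7; (Z)-4-bromo-2-formylbut-1-enyl on C-6), via diol lactone 8 (not isolated)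
Conditions: (i) TFA–H2O (9:1), 0 °C, then evaporation; (ii) NaIO4, THF–pH 7 buffer, 0 °C; crude product used at once
Reagents that add atoms: none
Why: Aqueous acid hydrolyses the isopropylidene acetal and periodate then cleaves the cis-1,2-diol (Malaprade glycol cleavage) at neutral pH, which removes the temporary C-8–C-15 bond, leaves C-6, C-7 and C-11 untouched and keeps the 4,5-alkene geometry imposed by the former ring (C-15 cis to C-6).

**Step 6**
Reactants: 9 dialdehyde lactone
Product: 10 hydroxy aldehyde (C-15 CH2OH; C-8 CHO)
Conditions: CeCl3·7H2O (1 equiv), NaBH4 (0.5 equiv), EtOH–H2O, −15 °C; pH 7 quench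
Reagents that add atoms: none
Why: In this Luche-type chemoselective reduction the saturated C-8 aldehyde should be tied up as its hydrate/hemiacetal while the conjugated C-15 aldehyde undergoes 1,2-reduction, and the cold near-neutral medium should spare the epimerisable C-7 centre and the β-acyloxy aldehyde.

**Step 7**
Reactants: 10 hydroxy aldehyde
Product: 11 silyloxy aldehyde (C-15 OTBS; C-8 CHO)
Conditions: TBSCl (1.1 equiv), imidazole, CH2Cl2, 0 °C
Reagents that add atoms: tert-butyldimethylsilyl chloride (CC(C)(C)[Si](C)(C)Cl)
Why: Imidazole-mediated silylation of the primary allylic alcohol is fast at 0 °C, and the weak base should not trigger β-elimination of the lactone carboxylate.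

**Step 8**
Reactants: 11 silyloxy aldehyde; 12 allenylboronic acid pinacol ester
Product: 14 (8S)-homopropargylic alcohol, via pinacol borate ester 13 (not isolated)
Conditions: (S)-TRIP phosphoric acid (10 mol %), 4 Å MS, toluene, −20 °C; aqueous NaHCO3 work-up
Reagents that add atoms: none
Why: In this chiral phosphoric acid-catalysed propargylation the allenylboronate adds through a closed six-membered SE2′ transition state organised by the catalyst, so the catalyst enantiomer selected for Si-face attack should set C-8 as S while forming C-8–C-9 under neutral conditions; the sense is to be checked by Mosher analysis and the antipodal catalyst used if it is reversed.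

**Step 9**
Reactants: 14 (8S)-homopropargylic alcohol
Product: 16 (E)-iodoalkene alcohol (C-10 methyl; C-1 iodide), via alkenylalane 15 (not isolated)
Conditions: AlMe3 (4 equiv), Cp2ZrCl2 (0.5 equiv), H2O (1.5 equiv), CH2Cl2, −20 °C; then I2, THF, −30 to 0 °C; Rochelle salt work-up
Reagents that add atoms: trimethylaluminium (C[Al](C)C); iodine (II)
Why: Negishi zirconium-catalysed methylalumination adds CH3 and Al syn across the terminal alkyne with methyl on the internal carbon C-10, and iodinolysis with retention gives the (E)-iodoalkene (C-9 trans to iodine); the hydroxyl is carried as its aluminium alkoxide and the low-temperature water-accelerated protocol should leave lactone, bromide and silyl ether intact.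

**Step 10**
Reactants: 16 (E)-iodoalkene alcohol
Product: 17 diene iodoalkene (C-2=C-3 vinyl on C-4)
Conditions: DBU (3 equiv), toluene, 80 °C
Reagents that add atoms: none
Why: E2 dehydrobromination, favoured because the β-hydrogens on C-3 are allylic and the product is a conjugated diene, should unveil the terminal vinyl group needed for hydroboration.

**Step 11**
Reactants: 17 diene iodoalkene; 18 9-borabicyclo[3.3.1]nonane
Product: 20 macrocyclic alcohol (cis-fused germacranolide; 8-OH; 15-OTBS), via B-alkyl borane 19 (not isolated)
Conditions: 18 (2.5 equiv), THF, 0 to 23 °C; then slow addition to Pd(dppf)Cl2 (20 mol %), AsPh3 (20 mol %), aq. K3PO4, DMF–THF, 45 °C, final concentration 1 mM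
Reagents that add atoms: none
Why: In this B-alkyl Suzuki–Miyaura macrocyclisation 9-BBN should hydroborate only the monosubstituted vinyl group with boron on terminal C-2 (the hydroxyl is transiently O-borylated), and after oxidative addition of the C-1–I bond with retention the base-activated alkyl group transmetalates and reductive elimination closes the ten-membered ring at C-1–C-2, helped by high dilution and the cis arrangement of the two arms on the lactone.

**Step 12**
Reactants: 21 ethyl 2-(hydroxymethyl)acrylate
Product: 22 ethyl 2-[(tert-butyldimethylsilyloxy)methyl]acrylate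
Conditions: TBSCl, imidazole, CH2Cl2, 0 to 23 °C
Reagents that add atoms: tert-butyldimethylsilyl chloride (CC(C)(C)[Si](C)(C)Cl)
Why: Standard silylation of a primary allylic alcohol.

**Step 13**
Reactants: 22 ethyl 2-[(tert-butyldimethylsilyloxy)methyl]acrylate
Product: 23 2-[(tert-butyldimethylsilyloxy)methyl]acrylic acid
Conditions: LiOH·H2O, THF–H2O, 0 °C; 1 M HCl to pH 3 at 0 °C
Reagents that add atoms: lithium hydroxide ([Li+].[OH-])
Why: Saponification of the ethyl ester at 0 °C followed by brief cold acidification should give the free acid without loss of the silyl ether.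

**Step 14**
Reactants: 20 macrocyclic alcohol; 23 2-[(tert-butyldimethylsilyloxy)methyl]acrylic acid; 24 2,4,6-trichlorobenzoyl chloride
Product: 26 bis-silyl ether of the target, via mixed anhydride 25 (not isolated)
Conditions: 23, 24, Et3N, toluene, 0 °C; then 20, DMAP, 23 °C
Reagents that add atoms: none
Why: In the Yamaguchi esterification the mixed anhydride acylates DMAP and the acylpyridinium esterifies the only free hydroxyl (C-8) with retention at C-8.

**Step 15**
Reactants: 26 bis-silyl ether of the target
Product: 27 CNP0167163.2
Conditions: HF·pyridine, pyridine, THF, 0 to 23 °C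
Reagents that add atoms: none
Why: Buffered fluoride should cleave both primary silyl ethers without base (no epimerisation or acyl migration) and without the strong acid that would trigger transannular cyclisation of the 1(10),4-diene.

**Compound list**

1 | (2-bromoethyl)benzene | BrCCc1ccccc1 | starting material
2 | (1S,2R)-3-(2-bromoethyl)cyclohexa-3,5-diene-1,2-diol | O[C@H]1C=CC=C(CCBr)[C@H]1O | intermediate
3 | (3aR,7aS)-4-(2-bromoethyl)-2,2-dimethyl-3a,7a-dihydro-1,3-benzodioxole | CC1(C)O[C@H]2C=CC=C(CCBr)[C@H]2O1 | intermediate
4 | methylmalonic acid | CC(C(=O)O)C(=O)O | starting material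
5 | bicyclic lactone acid: acetonide-protected cyclohexene with cis-fused γ-lactone (O on C-6, C-11 on C-7, both anti to the acetonide), C-11 bearing CH3 and CO2H, C-11 epimers | CC1(C(=O)O)C(=O)O[C@@H]2C=C(CCBr)[C@H]3OC(C)(C)O[C@H]3[C@H]12 | intermediate
6 | 11-epi lactone (methyl on the concave face, cis to C-8) | C[C@@H]1C(=O)O[C@@H]2C=C(CCBr)[C@H]3OC(C)(C)O[C@H]3[C@H]12 | intermediate
7 | acetonide lactone, 11R (methyl cis to H-7, trans to C-8) | C[C@H]1C(=O)O[C@@H]2C=C(CCBr)[C@H]3OC(C)(C)O[C@H]3[C@H]12 | intermediate
8 | diol lactone (cis-8,15-diol on the cyclohexene, anti to the lactone) | C[C@H]1C(=O)O[C@@H]2C=C(CCBr)[C@@H](O)[C@@H](O)[C@H]12 | intermediate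
9 | dialdehyde lactone: 3-methyl-γ-butyrolactone with CHO (C-8) on C-7 and (Z)-4-bromo-2-formylbut-1-enyl on C-6; C-6/C-7 substituents cis, 11-methyl trans to C-8 | C[C@H]1C(=O)O[C@H](/C=C(/CCBr)C=O)[C@@H]1C=O | intermediate
10 | hydroxy aldehyde (C-15 CH2OH, C-8 CHO; ring stereochemistry as in 9) | C[C@H]1C(=O)O[C@H](/C=C(/CCBr)CO)[C@@H]1C=O | intermediate
11 | silyloxy aldehyde (C-15 OTBS, C-8 CHO) | C[C@H]1C(=O)O[C@H](/C=C(/CCBr)CO[Si](C)(C)C(C)(C)C)[C@@H]1C=O | intermediate
12 | allenylboronic acid pinacol ester | C=C=CB1OC(C)(C)C(C)(C)O1 | starting material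
13 | pinacol borate ester of 14 | C[C@H]1C(=O)O[C@H](/C=C(/CCBr)CO[Si](C)(C)C(C)(C)C)[C@@H]1[C@@H](OB2OC(C)(C)C(C)(C)O2)CC#C | intermediate
14 | (8S)-homopropargylic alcohol | C[C@H]1C(=O)O[C@H](/C=C(/CCBr)CO[Si](C)(C)C(C)(C)C)[C@@H]1[C@@H](O)CC#C | intermediate
15 | (E)-alkenyl(dimethyl)alane, C-8 oxygen as dimethylaluminium alkoxide | C[C@H]1C(=O)O[C@H](/C=C(/CCBr)CO[Si](C)(C)C(C)(C)C)[C@@H]1[C@@H](O[Al](C)C)C/C(C)=C/[Al](C)C | intermediate
16 | (E)-iodoalkene alcohol (C-10 methyl, C-1 iodide, 8S-OH, C-2 bromide) | C[C@H]1C(=O)O[C@H](/C=C(/CCBr)CO[Si](C)(C)C(C)(C)C)[C@@H]1[C@@H](O)C/C(C)=C/I | intermediate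
17 | diene iodoalkene (vinyl C-3=C-2 on C-4) | C[C@H]1C(=O)O[C@H](/C=C(/C=C)CO[Si](C)(C)C(C)(C)C)[C@@H]1[C@@H](O)C/C(C)=C/I | intermediate
18 | 9-borabicyclo[3.3.1]nonane (9-BBN) | B1C2CCCC1CCC2 | starting material
19 | B-alkyl borane (9-BBN on C-2; C-8 oxygen O-borylated) | C[C@H]1C(=O)O[C@H](/C=C(/CCB2C3CCCC2CCC3)CO[Si](C)(C)C(C)(C)C)[C@@H]1[C@@H](OB2C3CCCC2CCC3)C/C(C)=C/I | intermediate
20 | macrocyclic alcohol: (6R,7S,8S,11R)-8-hydroxy-15-(tert-butyldimethylsilyloxy)-11,13-dihydrogermacra-1(10),4-dien-12,6-olide | O[C@H]1C/C(C)=C/CC/C(CO[Si](C)(C)C(C)(C)C)=C/[C@H]2OC(=O)[C@H](C)[C@@H]12 | intermediate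
21 | ethyl 2-(hydroxymethyl)acrylate | C=C(CO)C(=O)OCC | starting material
22 | ethyl 2-[(tert-butyldimethylsilyloxy)methyl]acrylate | C=C(CO[Si](C)(C)C(C)(C)C)C(=O)OCC | intermediate
23 | 2-[(tert-butyldimethylsilyloxy)methyl]acrylic acid | C=C(CO[Si](C)(C)C(C)(C)C)C(=O)O | intermediate
24 | 2,4,6-trichlorobenzoyl chloride | O=C(Cl)c1c(Cl)cc(Cl)cc1Cl | starting material
25 | mixed anhydride of 23 and 2,4,6-trichlorobenzoic acid | C=C(CO[Si](C)(C)C(C)(C)C)C(=O)OC(=O)c1c(Cl)cc(Cl)cc1Cl | intermediate
26 | bis-silyl ether of the target (TBS on C-15 oxygen and on the side-chain CH2O) | C=C(CO[Si](C)(C)C(C)(C)C)C(=O)O[C@H]1C/C(C)=C/CC/C(CO[Si](C)(C)C(C)(C)C)=C/[C@H]2OC(=O)[C@H](C)[C@@H]12 | intermediate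
27 | CNP0167163.2: (6R,7S,8S,11R)-15-hydroxy-8-[2-(hydroxymethyl)acryloyloxy]-11,13-dihydrogermacra-1(10),4-dien-12,6-olide | C=C(CO)C(=O)O[C@H]1C/C(C)=C/CC/C(CO)=C/[C@H]2OC(=O)[C@H](C)[C@@H]12 | target

**Step count**

Total: 15 steps. Longest linear sequence: 13 steps (steps 1–11, 14, 15); steps 12–13 make the side-chain acid.

**Steps most likely to fail**

1. Step 3. What may go wrong: acid-promoted loss of the acetonide followed by aromatisation of the diene, further oxidation of the product alkene, or capture of the allyl cation by acetate instead of the internal carboxyl. The fallback sets out from 3 and returns at 7. It replaces the oxidative enolate chemistry by neutral iodine-atom-transfer radical addition (Kharasch type) of 2-iodopropanoic acid (Et3B/air, CH2Cl2, 0 °C). This should give the allylic iodo acid F1, with C-11 on C-7 anti to the acetonide and iodine on C-6 on the opposite face. NaHCO3 in DMF at 40 °C then closes the lactone by intramolecular displacement of the allylic iodide with inversion at C-6 (an allyl-transposed iodide would converge by SN2′), and DBU equilibration as in step 4 gives 7. No malonate activating group and no decarboxylation are needed.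

2. Step 11. What may go wrong: oligomerisation competing with closure of the strained (E,E)-cyclodecadiene, β-hydride elimination or protodeboronation of the alkyl-metal species, and incomplete or unselective hydroboration of the diene. The fallback sets out from 16 (so step 10 is skipped) and returns at 20. The C-8 hydroxyl is silylated (TMSCl, imidazole) and the bromide exchanged (NaI, acetone, Finkelstein) to give the alkyl iodide TMS ether F2. Zinc dust with LiCl in THF at 25 °C should insert selectively into the sp3 C–I bond to give the alkylzinc iodide F3. Slow addition of F3 to Pd2(dba)3/SPhos in THF–NMP at 40 °C closes the ring by intramolecular Negishi coupling to the macrocyclic TMS ether F4, and a citric acid work-up removes the TMS group to give 20.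

3. Step 6 (with the crude product of step 5). What may go wrong: epimerisation at C-7 next to the C-8 aldehyde, β-elimination of the C-6 carboxylate from the β-acyloxy aldehyde, and incomplete discrimination between the two aldehydes. The fallback sets out from 9 and returns at 11. The saturated aldehyde is first protected selectively as its dimethyl acetal (HC(OMe)3, CeCl3·7H2O, MeOH, 23 °C) to give the enal acetal F5. Plain NaBH4 reduction (MeOH, 0 °C) gives the allylic alcohol acetal F6 and TBSCl/imidazole gives the silyl ether acetal F7. Mild acetal hydrolysis (LiBF4, wet MeCN) then releases the aldehyde 11 only just before step 8.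

**Further compounds**

F1 | step 3 | allylic iodo acid: acetonide cyclohexene with CH(CH3)CO2H on C-7 (anti to acetonide) and iodine on C-6 (trans to it) | CC(C(=O)O)[C@@H]1[C@@H](I)C=C(CCBr)[C@H]2OC(C)(C)O[C@@H]12
F2 | step 11 | alkyl iodide TMS ether of 16 (C-2 iodide, C-8 OTMS) | C[C@H]1C(=O)O[C@H](/C=C(/CCI)CO[Si](C)(C)C(C)(C)C)[C@@H]1[C@@H](O[Si](C)(C)C)C/C(C)=C/I
F3 | step 11 | alkylzinc iodide (zinc on C-2) | C[C@H]1C(=O)O[C@H](/C=C(/CC[Zn]I)CO[Si](C)(C)C(C)(C)C)[C@@H]1[C@@H](O[Si](C)(C)C)C/C(C)=C/I
F4 | step 11 | macrocyclic TMS ether of 20 | C[Si](C)(C)O[C@H]1C/C(C)=C/CC/C(CO[Si](C)(C)C(C)(C)C)=C/[C@H]2OC(=O)[C@H](C)[C@@H]12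
F5 | step 6 | enal with C-8 dimethyl acetal | C[C@H]1C(=O)O[C@H](/C=C(/CCBr)C=O)[C@@H]1C(OC)OC
F6 | step 6 | allylic alcohol with C-8 dimethyl acetal | C[C@H]1C(=O)O[C@H](/C=C(/CCBr)CO)[C@@H]1C(OC)OC
F7 | step 6 | TBS ether with C-8 dimethyl acetal | C[C@H]1C(=O)O[C@H](/C=C(/CCBr)CO[Si](C)(C)C(C)(C)C)[C@@H]1C(OC)OC
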